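**Plan**

Rings: A = the methoxy/hydroxy ring, B = the meta-linked ring, C = the hydroxy ring that carries the aryloxy group, D = the para-linked ring.
1. The retrosynthesis first cuts the bond between C-2 of ring A and its benzylic CH2 (at the ketone level), together with the C-1–O bond of ring A. Both come from adding the O and C ends of an arylacetic acid across an aryne of ring A.
2. Enabling feature: on ring A the phenolic O (C-1), the benzylic carbon (C-2) and the aryloxy O (C-3) sit on three adjacent carbons. A carboxyl group can therefore be delivered across a C-1/C-2 aryne, and the C-3 aryloxy group beside the triple bond fixes the orientation.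
3. Further cuts: the CH2CH2 bridge between B and C (Wittig, then H2), the A–O–B ether (SNAr) and the C–O–D ether (Ullmann).
4. Forward: C–O–D aldehyde 4 (2 steps); A–O–B o-silylaryl triflate and phosphonium salt 14 (5 steps); Wittig and hydrogenation to seco acid 16; aryne ring closure to the 18-membered ketone 18; reduction and deprotection to 19.
5. Stereochemistry: the target is achiral with no stereocentre; the alkene geometry of 15 is erased by hydrogenation.

Key step: step 10

Assumption: 6-bromo-2-fluoro-3-methoxybenzaldehyde (5) and benzyl 2-(4-hydroxyphenyl)acetate (3) are taken as purchasable building blocks.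

**Route**

Step 1
Reactants: 1 3-bromo-4-hydroxybenzaldehyde
Product: 2 3-bromo-4-(methoxymethoxy)benzaldehyde
Conditions: MOMCl, i-Pr2NEt, CH2Cl2, 0 °C → rt
Reagents that add atoms: chloromethyl methyl ether, COCCl
Why: Williamson-type O-alkylation of the phenol (acidified by the para-formyl group) with the α-chloro ether should give the MOM ether, which is stable to base, fluoride and hydrogenation and is removed by acid at the end.

Step 2
Reactants: 2 3-bromo-4-(methoxymethoxy)benzaldehyde; 3 benzyl 2-(4-hydroxyphenyl)acetate
Product: 4 benzyl 2-[4-[5-formyl-2-(methoxymethoxy)phenoxy]phenyl]acetate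
Conditions: CuI (10 mol%), N,N-dimethylglycine·HCl (30 mol%), Cs2CO3, 1,4-dioxane, 90 °C
Reagents that add atoms: none
Why: Amino acid-promoted Ullmann diaryl ether coupling of the aryl bromide with the phenoxide should form the C–O–D ether at a temperature that the aldehyde, the MOM acetal and the benzyl ester tolerate.

Step 3
Reactants: 5 6-bromo-2-fluoro-3-methoxybenzaldehyde; 6 3-(hydroxymethyl)phenol
Product: 7 6-bromo-2-[3-(hydroxymethyl)phenoxy]-3-methoxybenzaldehyde
Conditions: K2CO3, DMF, 90 °C
Reagents that add atoms: none
Why: SNAr of the fluoride ortho to the formyl group by the phenoxide (Meisenheimer pathway) should form the A–O–B ether, since fluoride is a far better SNAr leaving group than bromide and carbonate does not ionise the benzylic alcohol.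

Step 4
Reactants: 7 6-bromo-2-[3-(hydroxymethyl)phenoxy]-3-methoxybenzaldehyde
Product: 9 6-bromo-2-[3-(hydroxymethyl)phenoxy]-3-methoxyphenol, via aryl formate 8 (not isolated)
Conditions: mCPBA, CH2Cl2, 0 °C → rt; then K2CO3 (cat.), MeOH, rt
Reagents that add atoms: meta-chloroperoxybenzoic acid, O=C(OO)c1cccc(Cl)c1
Why: Baeyer–Villiger (Dakin-type) oxidation of the di-ortho-substituted, ortho-aryloxy benzaldehyde should proceed with aryl migration in the Criegee adduct to the formate, which methanolysis cleaves to the phenol that later becomes the triflate oxygen.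

Step 5
Reactants: 9 6-bromo-2-[3-(hydroxymethyl)phenoxy]-3-methoxyphenol
Product: 12 [2-[3-(hydroxymethyl)phenoxy]-3-methoxy-6-(trimethylsilyl)phenyl] trifluoromethanesulfonate, via bis(trimethylsilyl) ether 10 (not isolated), via O-silylated triflate 11 (not isolated)
Conditions: HMDS, THF, 65 °C, evaporate; n-BuLi, THF, −100 °C; Tf2O, −100 °C → rt; then 1 M HCl, THF, 0 °C
Reagents that add atoms: hexamethyldisilazane, C[Si](C)(C)N[Si](C)(C)C; trifluoromethanesulfonic anhydride, O=S(=O)(OS(=O)(=O)C(F)(F)F)C(F)(F)F
Why: Br/Li exchange on the O-silylated bromophenol should trigger a retro-Brook 1,3 O→C silyl shift, and the resulting lithium phenoxide is trapped as the triflate, while the labile primary silyl ether is hydrolysed in the mild acidic work-up.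

Step 6
Reactants: 12 [2-[3-(hydroxymethyl)phenoxy]-3-methoxy-6-(trimethylsilyl)phenyl] trifluoromethanesulfonate
Product: 13 [2-[3-(bromomethyl)phenoxy]-3-methoxy-6-(trimethylsilyl)phenyl] trifluoromethanesulfonate
Conditions: CBr4, PPh3, CH2Cl2, 0 °C
Reagents that add atoms: carbon tetrabromide, BrC(Br)(Br)Br
Why: Appel bromination (SN2 on the alkoxyphosphonium ion) is neutral and fluoride-free, so the aryl triflate and the aryl silane should be untouched.

Step 7
Reactants: 13 [2-[3-(bromomethyl)phenoxy]-3-methoxy-6-(trimethylsilyl)phenyl] trifluoromethanesulfonate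
Product: 14 [3-[2-methoxy-6-(trifluoromethylsulfonyloxy)-5-(trimethylsilyl)phenoxy]benzyl]triphenylphosphonium bromide
Conditions: PPh3, toluene, 90 °C
Reagents that add atoms: triphenylphosphine, c1ccc(P(c2ccccc2)c2ccccc2)cc1
Why: SN2 quaternisation of triphenylphosphine by the benzylic bromide should give the salt, which precipitates from toluene.

Step 8
Reactants: 14 [3-[2-methoxy-6-(trifluoromethylsulfonyloxy)-5-(trimethylsilyl)phenoxy]benzyl]triphenylphosphonium bromide; 4 benzyl 2-[4-[5-formyl-2-(methoxymethoxy)phenoxy]phenyl]acetate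
Product: 15 benzyl 2-[4-[5-[2-[3-[2-methoxy-6-(trifluoromethylsulfonyloxy)-5-(trimethylsilyl)phenoxy]phenyl]ethenyl]-2-(methoxymethoxy)phenoxy]phenyl]acetate (E/Z mixture)
Conditions: NaHMDS, THF, −78 °C; then 4, −78 °C → rt
Reagents that add atoms: none
Why: Wittig olefination with the semi-stabilised benzylic ylide should join the two halves; a hindered amide base at −78 °C, with no fluoride or alkoxide, leaves the o-silylaryl triflate and the ester intact, and the E/Z ratio does not matter.

Step 9
Reactants: 15 benzyl 2-[4-[5-[2-[3-[2-methoxy-6-(trifluoromethylsulfonyloxy)-5-(trimethylsilyl)phenoxy]phenyl]ethenyl]-2-(methoxymethoxy)phenoxy]phenyl]acetate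
Product: 16 2-[4-[5-[2-[3-[2-methoxy-6-(trifluoromethylsulfonyloxy)-5-(trimethylsilyl)phenoxy]phenyl]ethyl]-2-(methoxymethoxy)phenoxy]phenyl]acetic acid
Conditions: H2 (1 atm), 10% Pd/C, EtOAc, rt
Reagents that add atoms: none
Why: Heterogeneous hydrogenation should saturate the stilbene and hydrogenolyse the benzyl ester in one operation; without added base the hindered aryl triflate, the aryl silane and the MOM acetal are expected to survive.

Step 10
Reactants: 16 2-[4-[5-[2-[3-[2-methoxy-6-(trifluoromethylsulfonyloxy)-5-(trimethylsilyl)phenoxy]phenyl]ethyl]-2-(methoxymethoxy)phenoxy]phenyl]acetic acid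
Product: 18 18-membered o-hydroxyaryl ketone (the ring of 19 with C=O at the CH2 next to ring A and a MOM ether on the ring C phenol), via aryne acid 17 (not isolated)
Conditions: CsF (10 equiv), THF (1 mM), sealed vessel, 110 °C
Reagents that add atoms: none
Why: Proposed new method: fluoride removes the silyl group and the ortho triflate leaves to give aryne 17; the cesium carboxylate at the far chain end adds through oxygen to the aryne carbon remote from the aryloxy group, giving a 20-membered aryl ester with an aryl anion beside the ester oxygen, and this anion attacks the ester carbonyl in a 4-exo-trig addition whose four-membered alkoxide opens to the phenoxide, so that the acyl carbon passes from O to C and the ring contracts to the 18-membered ketone. The closest known reaction type is the intermolecular formal insertion of arynes into the C–O bond of carboxylic acids to give o-hydroxyaryl ketones, an aryne variant of the anionic Fries 1,3 O→C acyl shift; its use to close a macrocycle is new. No stereocentre is formed. Three selectivities are needed: the site (O at C-1, acyl at C-2) should follow from the C-3 aryloxy group, whose inductive pull distorts the aryne so that nucleophiles add at the distal carbon and the charge develops next to the C–O bond, helped by the unsubstituted position beside C-1; ring closure over oligomerisation should follow from the 1 mM concentration, at which each aryne carries its own carboxylate; and acyl shift over protonation of the aryl anion should follow from the aprotic ether solvent, the low concentration of proton donors and the heat that the intermolecular reaction type also calls for. The MOM ether is required because a free ring C phenol would itself add to the aryne.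

Step 11
Reactants: 18 18-membered o-hydroxyaryl ketone
Product: 19 target CNP0179896.0
Conditions: Et3SiH (excess), TFA, CH2Cl2, 0 °C → rt
Reagents that add atoms: none
Why: Ionic hydrogenation of the o-hydroxyaryl ketone (hydride transfer to the protonated carbonyl, then to the benzylic cation or o-quinone methide) should give the CH2 group, while TFA cleaves the aryl MOM acetal by loss of the phenol and the silane scavenges the methoxymethyl cation.

**Compound list**

1 | 3-bromo-4-hydroxybenzaldehyde | O=Cc1ccc(O)c(Br)c1 | starting material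
2 | 3-bromo-4-(methoxymethoxy)benzaldehyde | COCOc1ccc(C=O)cc1Br | intermediate
3 | benzyl 2-(4-hydroxyphenyl)acetate | O=C(Cc1ccc(O)cc1)OCc1ccccc1 | starting material
4 | benzyl 2-[4-[5-formyl-2-(methoxymethoxy)phenoxy]phenyl]acetate | COCOc1ccc(C=O)cc1Oc1ccc(CC(=O)OCc2ccccc2)cc1 | intermediate
5 | 6-bromo-2-fluoro-3-methoxybenzaldehyde | COc1ccc(Br)c(C=O)c1F | starting material
6 | 3-(hydroxymethyl)phenol | OCc1cccc(O)c1 | starting material
7 | 6-bromo-2-[3-(hydroxymethyl)phenoxy]-3-methoxybenzaldehyde | COc1ccc(Br)c(C=O)c1Oc1cccc(CO)c1 | intermediate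
8 | [6-bromo-2-[3-(hydroxymethyl)phenoxy]-3-methoxyphenyl] formate | COc1ccc(Br)c(OC=O)c1Oc1cccc(CO)c1 | intermediate
9 | 6-bromo-2-[3-(hydroxymethyl)phenoxy]-3-methoxyphenol | COc1ccc(Br)c(O)c1Oc1cccc(CO)c1 | intermediate
10 | bis(trimethylsilyl) ether of 9 (phenol O and benzylic O silylated) | COc1ccc(Br)c(O[Si](C)(C)C)c1Oc1cccc(CO[Si](C)(C)C)c1 | intermediate
11 | [3-methoxy-6-(trimethylsilyl)-2-[3-[(trimethylsilyloxy)methyl]phenoxy]phenyl] trifluoromethanesulfonate | COc1ccc([Si](C)(C)C)c(OS(=O)(=O)C(F)(F)F)c1Oc1cccc(CO[Si](C)(C)C)c1 | intermediate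
12 | [2-[3-(hydroxymethyl)phenoxy]-3-methoxy-6-(trimethylsilyl)phenyl] trifluoromethanesulfonate | COc1ccc([Si](C)(C)C)c(OS(=O)(=O)C(F)(F)F)c1Oc1cccc(CO)c1 | intermediate
13 | [2-[3-(bromomethyl)phenoxy]-3-methoxy-6-(trimethylsilyl)phenyl] trifluoromethanesulfonate | COc1ccc([Si](C)(C)C)c(OS(=O)(=O)C(F)(F)F)c1Oc1cccc(CBr)c1 | intermediate
14 | [3-[2-methoxy-6-(trifluoromethylsulfonyloxy)-5-(trimethylsilyl)phenoxy]benzyl]triphenylphosphonium bromide | COc1ccc([Si](C)(C)C)c(OS(=O)(=O)C(F)(F)F)c1Oc1cccc(C[P+](c2ccccc2)(c2ccccc2)c2ccccc2)c1.[Br-] | intermediate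
15 | benzyl 2-[4-[5-[2-[3-[2-methoxy-6-(trifluoromethylsulfonyloxy)-5-(trimethylsilyl)phenoxy]phenyl]ethenyl]-2-(methoxymethoxy)phenoxy]phenyl]acetate (E/Z mixture) | COc1ccc([Si](C)(C)C)c(OS(=O)(=O)C(F)(F)F)c1Oc1cccc(C=Cc2ccc(OCOC)c(Oc3ccc(CC(=O)OCc4ccccc4)cc3)c2)c1 | intermediate
16 | 2-[4-[5-[2-[3-[2-methoxy-6-(trifluoromethylsulfonyloxy)-5-(trimethylsilyl)phenoxy]phenyl]ethyl]-2-(methoxymethoxy)phenoxy]phenyl]acetic acid (seco acid) | COc1ccc([Si](C)(C)C)c(OS(=O)(=O)C(F)(F)F)c1Oc1cccc(CCc2ccc(OCOC)c(Oc3ccc(CC(=O)O)cc3)c2)c1 | intermediate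
17 | aryne acid: seco acid 16 without SiMe3 and OTf, triple bond between those two ring A carbons (3-aryloxy-4-methoxybenzyne) | COC1=C(Oc2cccc(CCc3ccc(OCOC)c(Oc4ccc(CC(=O)O)cc4)c3)c2)C#CC=C1 | intermediate
18 | 18-membered o-hydroxyaryl ketone: ring of 19 with C=O at the CH2 attached to ring A and OMOM on ring C | COc1ccc(O)c2c1Oc1cccc(c1)CCc1ccc(OCOC)c(c1)Oc1ccc(cc1)CC2=O | intermediate
19 | CNP0179896.0, macrocyclic bis(bibenzyl) | COc1ccc(O)c2c1Oc1cccc(c1)CCc1ccc(O)c(c1)Oc1ccc(cc1)CC2 | target

**Count**

Total: 11 steps. Longest linear sequence: 9 steps (5 → 19, steps 3–11).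

**Steps most likely to fail**

Step 10 (Proposed new method). The aryne may be captured by the carboxylate of another molecule, giving oligomers, or the aryl anion may be protonated before the acyl shift, so that the reaction stops at the 20-membered aryl ester. The fallback uses the same aryne acyl transfer in its known intermolecular form and closes the ring by an intramolecular Wittig reaction; it sets out from 4 and 12 and comes back at 18. Saponification of 4 (LiOH, THF/H2O) should give 2-[4-[5-formyl-2-(methoxymethoxy)phenoxy]phenyl]acetic acid F1. Heating F1 with 12 and CsF in THF (sealed, 125 °C) should give the open-chain o-hydroxyaryl ketone 3-[4-[2-[6-hydroxy-2-[3-(hydroxymethyl)phenoxy]-3-methoxyphenyl]-2-oxoethyl]phenoxy]-4-(methoxymethoxy)benzaldehyde F2, with the same orientation control by the aryloxy group. Appel bromination (CBr4, PPh3) should give the benzylic bromide F3, and PPh3 in toluene the phosphonium bromide F4. Slow addition of F4 to NaOMe (2.2 equiv, CH2Cl2/MeOH, high dilution) should give the macrocyclic stilbene ketone F5; the phenoxide formed first keeps the ketone from enolising. Hydrogenation (H2, Pd/C, EtOAc) should then give 18.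

Step 4. Hydride instead of aryl migration in the Criegee adduct is possible, because the ortho bromine lowers the migratory aptitude of the ring; this would lead to the benzoic acid. The fallback installs the bromine after the oxidation; it sets out from 6 and comes back at 9. SNAr of 6 on commercial 2-fluoro-3-methoxybenzaldehyde (K2CO3, DMF, 90 °C) should give 2-[3-(hydroxymethyl)phenoxy]-3-methoxybenzaldehyde F6. mCPBA should convert it, through [2-[3-(hydroxymethyl)phenoxy]-3-methoxyphenyl] formate F7 and methanolysis, into 2-[3-(hydroxymethyl)phenoxy]-3-methoxyphenol F8. Amine-mediated ortho-selective bromination (NBS, cat. i-Pr2NH, CH2Cl2, 0 °C), in which the hydrogen-bonded N-bromoamine delivers bromine beside the hydroxyl group, should give 9.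

Step 11. Reduction may stop at the benzylic alcohol stage, or the MOM acetal may open reductively on the wrong side and leave a methyl ether on ring C. The fallback separates the two tasks and avoids acid in the reduction; it sets out from 18 and comes back at 19. Ethyl chloroformate and Et3N (THF, 0 °C) should give the ethyl carbonate of 18 F9. NaBH4 in THF/H2O should reduce the ketone, after which carbonate transfer and elimination give an o-quinone methide that takes up hydride, to give the MOM ether of 19 F10. HCl in MeOH (40 °C) should then remove the MOM group to give 19.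

**Further compounds**

F1 | step 10 | 2-[4-[5-formyl-2-(methoxymethoxy)phenoxy]phenyl]acetic acid | COCOc1ccc(C=O)cc1Oc1ccc(CC(=O)O)cc1
F2 | step 10 | 3-[4-[2-[6-hydroxy-2-[3-(hydroxymethyl)phenoxy]-3-methoxyphenyl]-2-oxoethyl]phenoxy]-4-(methoxymethoxy)benzaldehyde | COc1ccc(O)c(C(=O)Cc2ccc(Oc3cc(C=O)ccc3OCOC)cc2)c1Oc1cccc(CO)c1
F3 | step 10 | 3-[4-[2-[2-[3-(bromomethyl)phenoxy]-6-hydroxy-3-methoxyphenyl]-2-oxoethyl]phenoxy]-4-(methoxymethoxy)benzaldehyde | COc1ccc(O)c(C(=O)Cc2ccc(Oc3cc(C=O)ccc3OCOC)cc2)c1Oc1cccc(CBr)c1
F4 | step 10 | [3-[2-[2-[4-[5-formyl-2-(methoxymethoxy)phenoxy]phenyl]acetyl]-3-hydroxy-6-methoxyphenoxy]benzyl]triphenylphosphonium bromide | COc1ccc(O)c(C(=O)Cc2ccc(Oc3cc(C=O)ccc3OCOC)cc2)c1Oc1cccc(C[P+](c2ccccc2)(c2ccccc2)c2ccccc2)c1.[Br-]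
F5 | step 10 | macrocyclic stilbene ketone: 18 with CH=CH in place of the CH2CH2 bridge between rings B and C (E/Z mixture) | COc1ccc(O)c2c1Oc1cccc(c1)C=Cc1ccc(OCOC)c(c1)Oc1ccc(cc1)CC2=O
F6 | step 4 | 2-[3-(hydroxymethyl)phenoxy]-3-methoxybenzaldehyde | COc1cccc(C=O)c1Oc1cccc(CO)c1
F7 | step 4 | [2-[3-(hydroxymethyl)phenoxy]-3-methoxyphenyl] formate | COc1cccc(OC=O)c1Oc1cccc(CO)c1
F8 | step 4 | 2-[3-(hydroxymethyl)phenoxy]-3-methoxyphenol | COc1cccc(O)c1Oc1cccc(CO)c1
F9 | step 11 | ethyl carbonate of 18 (on the ring A phenol) | COc1ccc(OC(=O)OCC)c2c1Oc1cccc(c1)CCc1ccc(OCOC)c(c1)Oc1ccc(cc1)CC2=O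
F10 | step 11 | MOM ether of 19 (on the ring C phenol) | COc1ccc(O)c2c1Oc1cccc(c1)CCc1ccc(OCOC)c(c1)Oc1ccc(cc1)CC2
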